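**Retrosynthetic overview**
1. Target 21 ⇐ tricyclic diene 18 (C7=C8–C9=C10): site-selective mono-epoxidation and Pd(0) isomerisation turn the diene into the 8(9)-en-7-one.
2. 18 ⇐ monocyclic dienyne 17: one tandem ene–yne–ene ring-closing metathesis closes the cyclopentene (B) and the nine-membered azonine (C) together.
3. 17 ⇐ chloride 14 (amination/formylation) ⇐ 3-methyl enone 9: C1–O by Luche reduction, C3–O by OH-directed epoxidation and hydride opening (cis-1,3-diol).
4. 9 ⇐ (R)-5-methylcyclohexenone 1: α-alkynylation, trans-Sakurai allylation (C5), trans-alkylation (quaternary C15), then IBX desaturation, which erases the relay methyl stereocentre.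
5. Ring order: A comes from 1; B and C are formed simultaneously, late.

Atom labels (order of the target SMILES): C1 = CH–OAc, C2, C3 = C(Me)OAc, C4, C5 = ring-fusion CH, C6, C7 = C=O, C8, C9 = alkene CH, C10, C11, N, C12–C14, C15 = quaternary C. The target is (1S,3S,5S,15S), 8(9)-E.

Assumption: (R)-5-methylcyclohex-2-en-1-one (1) is bought as a catalogue chiral-pool compound (made from (R)-pulegone); all other starting materials are bulk chemicals.

**Route**

Step 1
Reactants: 1 (R)-5-methylcyclohex-2-en-1-one
Product: 2 (R)-2-iodo-5-methylcyclohex-2-en-1-one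
Conditions: I2, pyridine, CH2Cl2, 0 °C → rt
Reagents that add atoms: iodine, II
Why: α-iodination of an enone by conjugate addition of pyridine, iodination of the enolate and elimination (Johnson iodination) gives the cross-coupling handle without touching the stereocentre.

Step 2
Reactants: 2 (R)-2-iodo-5-methylcyclohex-2-en-1-one; 3 ethynyltrimethylsilane
Product: 4 (R)-5-methyl-2-[(trimethylsilyl)ethynyl]cyclohex-2-en-1-one
Conditions: PdCl2(PPh3)2 (5 mol %), CuI (10 mol %), i-Pr2NH, THF, 0 °C → rt
Reagents that add atoms: none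
Why: Sonogashira coupling of the vinyl iodide brings in the two carbons that become C8 and C9, the silyl cap protecting the alkyne C–H during the enolate chemistry that follows.

Step 3
Reactants: 4 (R)-5-methyl-2-[(trimethylsilyl)ethynyl]cyclohex-2-en-1-one; 5 allyltrimethylsilane
Product: 6 (3R,5R)-3-allyl-5-methyl-2-[(trimethylsilyl)ethynyl]cyclohexan-1-one (C2 epimer mixture)
Conditions: TiCl4, CH2Cl2, −78 °C; aq. NaHCO3
Reagents that add atoms: none
Why: Hosomi–Sakurai conjugate allylation, in which the allylsilane attacks the TiCl4-activated enone axially on the face opposite the ring methyl group and so sets C5 (allyl trans to methyl); the C2 epimers do not matter because this carbon is enolised in step 4.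

Step 4
Reactants: 6 (3R,5R)-3-allyl-5-methyl-2-[(trimethylsilyl)ethynyl]cyclohexan-1-one; 7 1-chloro-3-iodopropane
Product: 8 (2S,3R,5R)-3-allyl-2-(3-chloropropyl)-5-methyl-2-[(trimethylsilyl)ethynyl]cyclohexan-1-one
Conditions: KHMDS, THF, −78 °C; then 7, DMPU, −78 → 0 °C
Reagents that add atoms: none
Why: enolate C-alkylation, in which only the propargylic α-H is removed and the iodide end of 7 attacks anti to the neighbouring pseudo-axial allyl group, setting the quaternary centre C15 with the alkyne cis and the chloropropyl chain trans to the allyl group.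

Step 5
Reactants: 8 (2S,3R,5R)-3-allyl-2-(3-chloropropyl)-5-methyl-2-[(trimethylsilyl)ethynyl]cyclohexan-1-one
Product: 9 (5R,6S)-5-allyl-6-(3-chloropropyl)-3-methyl-6-[(trimethylsilyl)ethynyl]cyclohex-2-en-1-one
Conditions: IBX (2.5 equiv), DMSO, 75 °C
Reagents that add atoms: none
Why: IBX dehydrogenation of a ketone to an enone can only go towards C2–C3 because C15 is quaternary; it removes the methyl stereocentre once it has served as controller and gives the β-methyl enone from which C1 and C3 are set.

Step 6
Reactants: 9 (5R,6S)-5-allyl-6-(3-chloropropyl)-3-methyl-6-[(trimethylsilyl)ethynyl]cyclohex-2-en-1-one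
Product: 11 (1S,5R,6S)-5-allyl-6-(3-chloropropyl)-6-ethynyl-3-methylcyclohex-2-en-1-ol, via C-silylated allylic alcohol 10 (not isolated)
Conditions: NaBH4, CeCl3·7H2O, MeOH, −40 °C; then K2CO3, rt
Reagents that add atoms: none
Why: Luche 1,2-reduction, in which hydride adds to C1 axially, anti to the pseudo-axial alkyne on C15 and unhindered because C3 is sp2, giving the equatorial alcohol cis to the alkyne (C1 set); K2CO3/MeOH then protodesilylates the alkyne.

Step 7
Reactants: 11 (1S,5R,6S)-5-allyl-6-(3-chloropropyl)-6-ethynyl-3-methylcyclohex-2-en-1-ol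
Product: 12 (1R,2R,3S,4R,6S)-4-allyl-3-(3-chloropropyl)-3-ethynyl-6-methyl-7-oxabicyclo[4.1.0]heptan-2-ol (epoxide cis to OH)
Conditions: VO(acac)2 (5 mol %), t-BuOOH, toluene, 0 °C → rt
Reagents that add atoms: tert-butyl hydroperoxide, CC(C)(C)OO
Why: vanadium-catalysed hydroxyl-directed epoxidation delivers oxygen to the alkene face syn to the C1 hydroxyl and ignores the isolated terminal alkene and alkyne, so the C3–O bond is set cis to C1–O.

Step 8
Reactants: 12 (1R,2R,3S,4R,6S)-4-allyl-3-(3-chloropropyl)-3-ethynyl-6-methyl-7-oxabicyclo[4.1.0]heptan-2-ol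
Product: 13 (1S,3S,4S,5R)-5-allyl-4-(3-chloropropyl)-4-ethynyl-1-methylcyclohexane-1,3-diol
Conditions: LiAlH4, THF, 0 °C → rt; aq. NaOH work-up
Reagents that add atoms: none
Why: SN2 hydride opening of the trisubstituted epoxide at the secondary carbon C2 (as in the reduction of 1-methylcyclohexene oxides to tertiary alcohols) leaves the C3–O bond of step 7 intact and gives the cis-1,3-diol; the primary chloride, the alkene and the alkyne are not reduced at this temperature.

Step 9
Reactants: 13 (1S,3S,4S,5R)-5-allyl-4-(3-chloropropyl)-4-ethynyl-1-methylcyclohexane-1,3-diol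
Product: 14 (1S,3S,4S,5R)-5-allyl-4-(3-chloropropyl)-4-ethynyl-1-methylcyclohexane-1,3-diyl diacetate
Conditions: Ac2O, Sc(OTf)3 (5 mol %), MeCN, −20 → 0 °C
Reagents that add atoms: acetic anhydride, CC(=O)OC(C)=O
Why: Lewis-acid-catalysed acetylation esterifies the hindered secondary and the tertiary alcohol without elimination and touches no stereocentre.

Step 10
Reactants: 14 (1S,3S,4S,5R)-5-allyl-4-(3-chloropropyl)-4-ethynyl-1-methylcyclohexane-1,3-diyl diacetate; 15 allylamine
Product: 17 (1S,3S,4S,5R)-5-allyl-4-{3-[allyl(formyl)amino]propyl}-4-ethynyl-1-methylcyclohexane-1,3-diyl diacetate, via secondary amine 16 (not isolated)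
Conditions: 15 (10 equiv), NaI (0.2 equiv), MeCN, 60 °C; evaporate; then HCO2Et, 55 °C
Reagents that add atoms: ethyl formate, CCOC=O
Why: SN2 amination of the primary chloride (iodide catalysis, excess amine against double alkylation) followed by N-formylation with ethyl formate installs N, C10, C11 and the formyl group only after the last hydride step, which a formamide would not survive.

Step 11
Reactants: 17 (1S,3S,4S,5R)-5-allyl-4-{3-[allyl(formyl)amino]propyl}-4-ethynyl-1-methylcyclohexane-1,3-diyl diacetate
Product: 18 tricyclic diene (rings A/B/C of the target with a C7=C8–C9=C10 diene, 9Z, in place of the enone; 1,3-diacetate, N-formyl; C1, C3, C5, C15 as in the target)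
Conditions: Grubbs II (10 mol %), CH2Cl2 (1 mM), 40 °C
Reagents that add atoms: none
Why: tandem ring-closing ene–yne–ene metathesis, in which the Ru alkylidene on the C5 allyl group adds 5-exo to the alkyne (cyclopentene, ring B) and the resulting vinyl carbene closes the azonine onto the N-allyl group (ring C, cis alkene enforced by ring size) with loss of ethene; no stereocentre is formed, the cis ring fusion being fixed by C5 and C15.

Step 12
Reactants: 18 tricyclic diene
Product: 21 target CNP0137427.1, via vinyl epoxide 19 (not isolated), via deconjugated ketone 20 (not isolated)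
Conditions: DMDO (1.05 equiv), acetone/CH2Cl2, −40 → 0 °C; evaporate; Pd(PPh3)4 (5 mol %), THF, rt; then DBU (0.2 equiv), rt
Reagents that add atoms: dimethyldioxirane, CC1(C)OO1
Why: DMDO epoxidises the electron-rich trisubstituted C7=C8 bond of the diene, Pd(0) ionises the vinyl epoxide to a π-allyl alkoxide that collapses by hydride shift to the C7 ketone (Pd-catalysed vinyl-epoxide-to-ketone isomerisation), and DBU moves the β,γ-alkene into conjugation as the ring-constrained alkylidene (C10 cis to C15 in the azonine, E as drawn).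

**Compound list**
1 | (R)-5-methylcyclohex-2-en-1-one | O=C1C[C@H](C)CC=C1 | starting material
2 | (R)-2-iodo-5-methylcyclohex-2-en-1-one | O=C1C[C@H](C)CC=C1I | intermediate
3 | ethynyltrimethylsilane | C#C[Si](C)(C)C | starting material
4 | (R)-5-methyl-2-[(trimethylsilyl)ethynyl]cyclohex-2-en-1-one | O=C1C[C@H](C)CC=C1C#C[Si](C)(C)C | intermediate
5 | allyltrimethylsilane | C=CC[Si](C)(C)C | starting material
6 | (3R,5R)-3-allyl-5-methyl-2-[(trimethylsilyl)ethynyl]cyclohexan-1-one (C2 epimers) | O=C1C[C@H](C)C[C@@H](CC=C)C1C#C[Si](C)(C)C | intermediate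
7 | 1-chloro-3-iodopropane | ClCCCI | starting material
8 | (2S,3R,5R)-3-allyl-2-(3-chloropropyl)-5-methyl-2-[(trimethylsilyl)ethynyl]cyclohexan-1-one | O=C1C[C@H](C)C[C@@H](CC=C)[C@@]1(CCCCl)C#C[Si](C)(C)C | intermediate
9 | (5R,6S)-5-allyl-6-(3-chloropropyl)-3-methyl-6-[(trimethylsilyl)ethynyl]cyclohex-2-en-1-one | O=C1C=C(C)C[C@@H](CC=C)[C@@]1(CCCCl)C#C[Si](C)(C)C | intermediate
10 | (1S,5R,6S)-5-allyl-6-(3-chloropropyl)-3-methyl-6-[(trimethylsilyl)ethynyl]cyclohex-2-en-1-ol | O[C@H]1C=C(C)C[C@@H](CC=C)[C@@]1(CCCCl)C#C[Si](C)(C)C | intermediate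
11 | (1S,5R,6S)-5-allyl-6-(3-chloropropyl)-6-ethynyl-3-methylcyclohex-2-en-1-ol | O[C@H]1C=C(C)C[C@@H](CC=C)[C@@]1(CCCCl)C#C | intermediate
12 | (1R,2R,3S,4R,6S)-4-allyl-3-(3-chloropropyl)-3-ethynyl-6-methyl-7-oxabicyclo[4.1.0]heptan-2-ol | O[C@H]1[C@H]2O[C@@]2(C)C[C@@H](CC=C)[C@@]1(CCCCl)C#C | intermediate
13 | (1S,3S,4S,5R)-5-allyl-4-(3-chloropropyl)-4-ethynyl-1-methylcyclohexane-1,3-diol | O[C@H]1C[C@@](C)(O)C[C@@H](CC=C)[C@@]1(CCCCl)C#C | intermediate
14 | (1S,3S,4S,5R)-5-allyl-4-(3-chloropropyl)-4-ethynyl-1-methylcyclohexane-1,3-diyl diacetate | CC(=O)O[C@H]1C[C@@](C)(OC(C)=O)C[C@@H](CC=C)[C@@]1(CCCCl)C#C | intermediate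
15 | allylamine (prop-2-en-1-amine) | NCC=C | starting material
16 | (1S,3S,4S,5R)-5-allyl-4-[3-(allylamino)propyl]-4-ethynyl-1-methylcyclohexane-1,3-diyl diacetate | CC(=O)O[C@H]1C[C@@](C)(OC(C)=O)C[C@@H](CC=C)[C@@]1(CCCNCC=C)C#C | intermediate
17 | (1S,3S,4S,5R)-5-allyl-4-{3-[allyl(formyl)amino]propyl}-4-ethynyl-1-methylcyclohexane-1,3-diyl diacetate | CC(=O)O[C@H]1C[C@@](C)(OC(C)=O)C[C@@H](CC=C)[C@@]1(CCCN(C=O)CC=C)C#C | intermediate
18 | tricyclic diene: target skeleton with C7=C8–C9=C10 (9Z) instead of the enone | CC(=O)O[C@H]1C[C@@](C)(OC(C)=O)C[C@H]2CC=C3/C=C\CN(C=O)CCC[C@@]321 | intermediate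
19 | 7,8-epoxide of 18 (epoxide configuration not controlled, lost in the next stage) | CC(=O)O[C@H]1C[C@@](C)(OC(C)=O)C[C@H]2CC3OC34/C=C\CN(C=O)CCC[C@@]421 | intermediate
20 | deconjugated ketone: C7 ketone, C8–H, 9Z-alkene (C8 epimers) | CC(=O)O[C@H]1C[C@@](C)(OC(C)=O)C[C@H]2CC(=O)C3/C=C\CN(C=O)CCC[C@@]321 | intermediate
21 | CNP0137427.1, (1S,3S,5S,15S)-1,3-diacetoxy-N-formyl 8(9)-E-en-7-one | CC(=O)O[C@H]1C[C@@](C)(OC(C)=O)C[C@H]2CC(=O)/C3=C/CCN(C=O)CCC[C@@]321 | target

**Step count**
Total steps: 12. Longest linear sequence: 12 (1 → 21).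

**Steps most likely to fail, with fallbacks**

Step 11 is the main risk: the nine-membered closure may lag behind the fast cyclopentene closure and give oligomers or stop at the monocyclic stage. The fallback sets out from 17 and separates the two events. Ring-closing enyne metathesis alone under ethene (Grubbs I, CH2Cl2, rt) gives the 1-vinylcyclopentene triene F2. F2 is then cyclised in a separate diene RCM (Hoveyda–Grubbs II, toluene, 0.5 mM, 80 °C, slow addition), which comes back to the route at 18.

Step 12 is the second risk: the π-allyl palladium alkoxide may eliminate towards C11 to give a dienyl formamide instead of shifting hydride to the ketone. The fallback sets out from 18. The epoxide 19 is isolated after DMDO treatment and opened reductively with SmI2 (THF/MeOH, −78 °C; electron transfer, protonation at C10) to the allylic alcohol F3 (C7–OH, C8=C9). F3 is oxidised with Dess–Martin periodinane and the route is rejoined at 21.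

Step 4 is the third risk: C-alkylation of a hindered tetrasubstituted enolate with an unactivated iodide can give low conversion or O-alkylation. The fallback sets out from 4 and bypasses 6. Copper-mediated conjugate allylation (allylMgBr, CuBr·SMe2, TMSCl, THF, −78 °C) traps the enolate as the silyl enol ether F1. MeLi then releases the regiodefined lithium enolate, which is alkylated with 7 in THF/HMPA, and the route is rejoined at 8.

Further compounds
F1 | step 4 | {[(3R,5R)-3-allyl-5-methyl-2-[(trimethylsilyl)ethynyl]cyclohex-1-en-1-yl]oxy}trimethylsilane | C[Si](C)(C)OC1=C(C#C[Si](C)(C)C)[C@H](CC=C)C[C@@H](C)C1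
F2 | step 11 | bicyclic triene: ring B closed, vinyl group on C8, N-allyl chain open | CC(=O)O[C@H]1C[C@@](C)(OC(C)=O)C[C@H]2CC=C(C=C)[C@]21CCCN(C=O)CC=C
F3 | step 12 | tricyclic allylic alcohol: C7–OH (epimers), 8(9)-E-alkene | CC(=O)O[C@H]1C[C@@](C)(OC(C)=O)C[C@H]2CC(O)/C3=C/CCN(C=O)CCC[C@@]321
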